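**Retrosynthetic overview**
1. The enone and the free phenol come last: dehydrogenation of a C7 ketone (only C6 carries a usable β-H) and methanolysis of an aryl acetate.
2. C3a-H and C4-O are set together by hydroboration of a Δ3a,4 alkene; the C3 carbinol by i-Pr addition to a C3 enone, both steered by the angular methyl.
3. Key step: the seven-membered ring and the C8a quaternary centre are made in one operation by a tandem alkoxide 5-exo-dig cyclisation/Claisen ring expansion of a 1-cyclopentenyl-pent-4-yn-1-ol.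
4. Absolute configuration enters once, by CBS reduction, and is passed from that carbinol to C8a through the [3,3] shift.
5. Ring order: the five-membered ring is bought (2-bromo-3-methylcyclopentenone); the seven-membered ring is formed second. No RCM and no hydrindane ring expansion.

Assumption: 2-bromo-3-methylcyclopent-2-en-1-one, 5-(trimethylsilyl)pent-4-ynoic acid and 4-acetoxybenzoyl chloride are catalogue compounds.
Locants follow azulene numbering: C3 carbinol, C3a/C8a ring fusion, C4 ester carbon, C6 methyl-bearing carbon, C7 ketone. β = face of the 8a-methyl.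

**Route**

Step 1
Reactants: 1 2-bromo-3-methylcyclopent-2-en-1-one
Product: 2 6-bromo-7-methyl-1,4-dioxaspiro[4.4]non-6-ene
Conditions: HOCH2CH2OH, p-TsOH (cat.), PhH, reflux, Dean–Stark
Reagents that add atoms: ethylene glycol, OCCO
Why: Acid-catalysed ketalisation masks the ketone so that the vinyl bromide can serve as an α-keto vinyl anion equivalent.

Step 2
Reactants: 3 5-(trimethylsilyl)pent-4-ynoic acid
Product: 4 N-methoxy-N-methyl-5-(trimethylsilyl)pent-4-ynamide
Conditions: CDI, CH2Cl2, rt; then MeNH(OMe)·HCl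
Reagents that add atoms: N,O-dimethylhydroxylamine hydrochloride, Cl.CNOC
Why: Weinreb amide formation through the acyl imidazolide gives an acyl donor that stops at the ketone stage.

Step 3
Reactants: 2 6-bromo-7-methyl-1,4-dioxaspiro[4.4]non-6-ene; 4 N-methoxy-N-methyl-5-(trimethylsilyl)pent-4-ynamide
Product: 6 1-(7-methyl-1,4-dioxaspiro[4.4]non-6-en-6-yl)-5-(trimethylsilyl)pent-4-yn-1-one, via vinyllithium 5 (not isolated)
Conditions: n-BuLi, THF, −78 °C; then 4, −78 → 0 °C; aq. NH4Cl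
Reagents that add atoms: none
Why: Br–Li exchange followed by Weinreb ketone synthesis joins the two fragments, the silyl group keeping the alkyne C–H from quenching the vinyllithium.

Step 4
Reactants: 6 1-(7-methyl-1,4-dioxaspiro[4.4]non-6-en-6-yl)-5-(trimethylsilyl)pent-4-yn-1-one
Product: 8 (S)-1-(7-methyl-1,4-dioxaspiro[4.4]non-6-en-6-yl)pent-4-yn-1-ol, via TMS-alkynol 7 (not isolated)
Conditions: (R)-Me-CBS (0.3 equiv), BH3·SMe2, THF, −30 °C; MeOH; then K2CO3, MeOH, rt
Reagents that add atoms: none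
Why: Corey–Bakshi–Shibata reduction with the fully substituted cyclopentenyl group as the large substituent gives the (S)-carbinol, and basic methanol then removes the alkynyl silane.

Step 5
Reactants: 8 (S)-1-(7-methyl-1,4-dioxaspiro[4.4]non-6-en-6-yl)pent-4-yn-1-ol
Product: 10 (8aR)-8a-methyl-1,2,5,6,8,8a-hexahydroazulene-3,7-dione 3-ethylene ketal (Δ3a,4), via 2-methylidene-oxolane 9 (not isolated)
Conditions: MeLi (0.1 equiv), phenetole, 200 °C (sealed tube or microwave)
Reagents that add atoms: none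
Why: Tandem oxyanionic 5-exo-dig hydroalkoxylation/Claisen ring expansion in which the new C8–C8a bond forms on the face from which the C–O bond leaves (α), so the (S)-carbinol gives the (R)-quaternary centre with the methyl β.

Step 6
Reactants: 10 (8aR)-8a-methyl-1,2,5,6,8,8a-hexahydroazulene-3,7-dione 3-ethylene ketal
Product: 11 (8aR)-6,8a-dimethyl-1,2,5,6,8,8a-hexahydroazulene-3,7-dione 3-ethylene ketal (C6 epimers; this centre is erased in step 12)
Conditions: LDA, THF, −78 °C; MeI
Reagents that add atoms: iodomethane, CI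
Why: Kinetic enolate alkylation occurs at C6 because the other α-carbon (C8) is neopentyl, next to the quaternary centre.

Step 7
Reactants: 11 (8aR)-6,8a-dimethyl-1,2,5,6,8,8a-hexahydroazulene-3,7-dione 3-ethylene ketal
Product: 13 (8aR)-6,8a-dimethyl-1,2,5,6,8,8a-hexahydroazulene-3,7-dione 7-ethylene ketal (C3 enone, Δ3a,4), via bis-ketal 12 (not isolated)
Conditions: TMSOCH2CH2OTMS, TMSOTf (cat.), CH2Cl2, −78 → −20 °C; crude product then 10% aq. oxalic acid on SiO2, CH2Cl2, rt
Reagents that add atoms: 1,2-bis(trimethylsilyloxy)ethane, C[Si](C)(C)OCCO[Si](C)(C)C; water, O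
Why: Noyori ketalisation protects C7, and the allylic C3 ketal then hydrolyses selectively because its oxocarbenium ion is allyl-stabilised and the product is a conjugated enone.

Step 8
Reactants: 13 (8aR)-6,8a-dimethyl-1,2,5,6,8,8a-hexahydroazulene-3,7-dione 7-ethylene ketal
Product: 14 (3R,8aR)-3-hydroxy-6,8a-dimethyl-3-(propan-2-yl)-2,3,5,6,8,8a-hexahydroazulen-7(1H)-one ethylene ketal (Δ3a,4; 3-OH β)
Conditions: i-PrMgCl, CeCl3, THF, −78 → 0 °C
Reagents that add atoms: isopropylmagnesium chloride, CC(C)[Mg]Cl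
Why: Organocerium 1,2-addition (Imamoto conditions) enters from the α face, away from the pseudo-axial β 8a-methyl, so the new hydroxyl is β and cis to that methyl.

Step 9
Reactants: 14 (3R,8aR)-3-hydroxy-6,8a-dimethyl-3-(propan-2-yl)-2,3,5,6,8,8a-hexahydroazulen-7(1H)-one ethylene ketal
Product: 16 (3R,3aS,4S,8aR)-3,4-dihydroxy-6,8a-dimethyl-3-(propan-2-yl)octahydroazulen-7(1H)-one ethylene ketal, via C4-alkylborane 15 (not isolated)
Conditions: BH3·THF, THF, 0 °C → rt; then NaOH, H2O2, 0 °C → rt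
Reagents that add atoms: hydrogen peroxide, OO
Why: Hydroboration–oxidation adds H (C3a) and OH (C4) syn from the α face, anti to both the angular methyl and the allylic C3–O bond (as in Δ5-steroids), which gives the trans ring fusion and the α C4 hydroxyl with boron on the less substituted carbon.

Step 10
Reactants: 16 (3R,3aS,4S,8aR)-3,4-dihydroxy-6,8a-dimethyl-3-(propan-2-yl)octahydroazulen-7(1H)-one ethylene ketal; 17 4-acetoxybenzoyl chloride
Product: 18 (3R,3aS,4S,8aR)-3-hydroxy-6,8a-dimethyl-7-oxo-3-(propan-2-yl)decahydroazulen-4-yl 4-acetoxybenzoate 7-ethylene ketal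
Conditions: pyridine, DMAP (cat.), CH2Cl2, 0 °C → rt
Reagents that add atoms: none
Why: DMAP-catalysed acylation takes the secondary C4 hydroxyl and leaves the tertiary C3 hydroxyl untouched.

Step 11
Reactants: 18 (3R,3aS,4S,8aR)-3-hydroxy-6,8a-dimethyl-7-oxo-3-(propan-2-yl)decahydroazulen-4-yl 4-acetoxybenzoate 7-ethylene ketal
Product: 19 (3R,3aS,4S,8aR)-3-hydroxy-6,8a-dimethyl-7-oxo-3-(propan-2-yl)decahydroazulen-4-yl 4-acetoxybenzoate
Conditions: PPTS, acetone/H2O, 50 °C
Reagents that add atoms: water, O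
Why: Mild acid-catalysed ketal hydrolysis frees the C7 ketone without touching the esters or the tertiary alcohol.

Step 12
Reactants: 19 (3R,3aS,4S,8aR)-3-hydroxy-6,8a-dimethyl-7-oxo-3-(propan-2-yl)decahydroazulen-4-yl 4-acetoxybenzoate
Product: 20 (3R,3aS,4S,8aR)-3-hydroxy-6,8a-dimethyl-7-oxo-3-(propan-2-yl)-1,2,3,3a,4,7,8,8a-octahydroazulen-4-yl 4-acetoxybenzoate
Conditions: IBX, DMSO, 65 °C
Reagents that add atoms: none
Why: IBX dehydrogenation of the ketone (Nicolaou type) can only give the C5=C6 enone, because C8 is attached to the quaternary C8a and has no β-hydrogen; the C6 epimers converge here.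

Step 13
Reactants: 20 (3R,3aS,4S,8aR)-3-hydroxy-6,8a-dimethyl-7-oxo-3-(propan-2-yl)-1,2,3,3a,4,7,8,8a-octahydroazulen-4-yl 4-acetoxybenzoate
Product: 21 lancerodiol p-hydroxybenzoate
Conditions: K2CO3 (0.2 equiv), MeOH, 0 °C
Reagents that add atoms: none
Why: Chemoselective methanolysis cleaves the phenolic acetate (phenoxide leaving group) far faster than the hindered alkyl benzoate.

**Compound list**
1 | 2-bromo-3-methylcyclopent-2-en-1-one | CC1=C(Br)C(=O)CC1 | starting material
2 | 6-bromo-7-methyl-1,4-dioxaspiro[4.4]non-6-ene | CC1=C(Br)C2(CC1)OCCO2 | intermediate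
3 | 5-(trimethylsilyl)pent-4-ynoic acid | C[Si](C)(C)C#CCCC(=O)O | starting material
4 | N-methoxy-N-methyl-5-(trimethylsilyl)pent-4-ynamide | C[Si](C)(C)C#CCCC(=O)N(C)OC | intermediate
5 | (7-methyl-1,4-dioxaspiro[4.4]non-6-en-6-yl)lithium | [Li]C1=C(C)CCC12OCCO2 | intermediate (not isolated)
6 | 1-(7-methyl-1,4-dioxaspiro[4.4]non-6-en-6-yl)-5-(trimethylsilyl)pent-4-yn-1-one | C[Si](C)(C)C#CCCC(=O)C1=C(C)CCC12OCCO2 | intermediate
7 | (S)-1-(7-methyl-1,4-dioxaspiro[4.4]non-6-en-6-yl)-5-(trimethylsilyl)pent-4-yn-1-ol | C[Si](C)(C)C#CCC[C@H](O)C1=C(C)CCC12OCCO2 | intermediate (not isolated)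
8 | (S)-1-(7-methyl-1,4-dioxaspiro[4.4]non-6-en-6-yl)pent-4-yn-1-ol | C#CCC[C@H](O)C1=C(C)CCC12OCCO2 | intermediate
9 | (S)-7-methyl-6-(5-methylideneoxolan-2-yl)-1,4-dioxaspiro[4.4]non-6-ene | C=C1CC[C@H](O1)C1=C(C)CCC12OCCO2 | intermediate (not isolated)
10 | (8aR)-8a-methyl-1,2,5,6,8,8a-hexahydroazulene-3,7-dione 3-ethylene ketal | O=C1CCC=C2C3(OCCO3)CC[C@]2(C)C1 | intermediate
11 | (8aR)-6,8a-dimethyl-1,2,5,6,8,8a-hexahydroazulene-3,7-dione 3-ethylene ketal (C6 epimers) | O=C1C(C)CC=C2C3(OCCO3)CC[C@]2(C)C1 | intermediate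
12 | (8aR)-6,8a-dimethyl-1,2,5,6,8,8a-hexahydroazulene-3,7-dione 3,7-bis(ethylene ketal) (C6 epimers) | CC1CC=C2C3(OCCO3)CC[C@]2(C)CC14OCCO4 | intermediate (not isolated)
13 | (8aR)-6,8a-dimethyl-1,2,5,6,8,8a-hexahydroazulene-3,7-dione 7-ethylene ketal (C6 epimers) | O=C1CC[C@]2(C)CC3(OCCO3)C(C)CC=C12 | intermediate
14 | (3R,8aR)-3-hydroxy-6,8a-dimethyl-3-(propan-2-yl)-2,3,5,6,8,8a-hexahydroazulen-7(1H)-one ethylene ketal (C6 epimers) | CC(C)[C@]1(O)CC[C@]2(C)CC3(OCCO3)C(C)CC=C12 | intermediate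
15 | C4-alkylborane of 14 (drawn as R–BH2; 3a-H α, 4-B α) | CC1C[C@H](B)[C@@H]2[C@](C)(CC[C@@]2(O)C(C)C)CC13OCCO3 | intermediate (not isolated)
16 | (3R,3aS,4S,8aR)-3,4-dihydroxy-6,8a-dimethyl-3-(propan-2-yl)octahydroazulen-7(1H)-one ethylene ketal (C6 epimers) | CC1C[C@H](O)[C@@H]2[C@](C)(CC[C@@]2(O)C(C)C)CC13OCCO3 | intermediate
17 | 4-acetoxybenzoyl chloride | CC(=O)Oc1ccc(cc1)C(Cl)=O | starting material
18 | (3R,3aS,4S,8aR)-3-hydroxy-6,8a-dimethyl-7-oxo-3-(propan-2-yl)decahydroazulen-4-yl 4-acetoxybenzoate 7-ethylene ketal (C6 epimers) | CC1C[C@H](OC(=O)c2ccc(OC(C)=O)cc2)[C@@H]2[C@](C)(CC[C@@]2(O)C(C)C)CC13OCCO3 | intermediate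
19 | (3R,3aS,4S,8aR)-3-hydroxy-6,8a-dimethyl-7-oxo-3-(propan-2-yl)decahydroazulen-4-yl 4-acetoxybenzoate (C6 epimers) | CC1C[C@H](OC(=O)c2ccc(OC(C)=O)cc2)[C@@H]2[C@](C)(CC[C@@]2(O)C(C)C)CC1=O | intermediate
20 | (3R,3aS,4S,8aR)-3-hydroxy-6,8a-dimethyl-7-oxo-3-(propan-2-yl)-1,2,3,3a,4,7,8,8a-octahydroazulen-4-yl 4-acetoxybenzoate | CC1=C[C@H](OC(=O)c2ccc(OC(C)=O)cc2)[C@@H]2[C@](C)(CC[C@@]2(O)C(C)C)CC1=O | intermediate
21 | lancerodiol p-hydroxybenzoate, (3R,3aS,4S,8aR)-3-hydroxy-6,8a-dimethyl-7-oxo-3-(propan-2-yl)-1,2,3,3a,4,7,8,8a-octahydroazulen-4-yl 4-hydroxybenzoate | CC1=C[C@H](OC(=O)c2ccc(O)cc2)[C@@H]2[C@](C)(CC[C@@]2(O)C(C)C)CC1=O | target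

**Step count**
Total: 13 steps. Longest linear sequence: 12 steps (1 → 21 through steps 1 and 3–13; step 2 is a one-step branch).

**Three steps most likely to fail, with fallbacks**

Step 5 (tandem cyclisation/Claisen). The risks are base-induced alkyne isomerisation, drift of the exocyclic enol ether into the ring, and a sluggish [3,3] shift onto a fully substituted alkene carbon. The fallback sets out from 8 and returns at 10. It replaces the thermal anionic cascade by a stepwise, metal-mediated sequence. Gold(I)-catalysed 5-exo-dig cycloisomerisation (Ph3PAuCl/AgOTf, K2CO3, CH2Cl2, rt) gives enol ether 9, now isolated. Triisobutylaluminium (CH2Cl2, −78 → 0 °C) then drives the ring expansion as a Lewis-acid-promoted Claisen and reduces the aluminium-bound ketone in the same pot. This gives the ring-expanded C7 carbinol (8aR)-7-hydroxy-8a-methyl-1,2,5,6,8,8a-hexahydroazulen-3(7H)-one ethylene ketal F1. Dess–Martin oxidation of this alcohol returns 10.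

Step 9 (hydroboration of 14). The alkene is flanked by two quaternary carbons, and the α-isopropyl group could override the face preference. The fallback sets out from 13 and returns at 16; it installs the C4 oxygen by conjugate borylation before the isopropyl group is present. Copper-catalysed β-borylation of enone 13 (CuCl, NaOt-Bu, DPEphos, B2pin2, MeOH, THF) adds boron to C4 from the α face, anti to the angular methyl. The copper enolate is protonated at C3a from the same open face, giving the C4 pinacol boronate ketone F2. NaBO3 oxidation with retention gives the β-hydroxy ketone F3. TESCl/imidazole gives the triethylsilyl ether F4. i-PrMgCl/CeCl3 now adds anti to the adjacent C4 branch and the angular methyl to give the tertiary alcohol F5. TBAF then delivers 16.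

Step 12 (IBX dehydrogenation). The risks are low conversion at the hindered α-methyl ketone or over-oxidation. The fallback sets out from 19 and returns at 21; it goes through a palladium enolate instead of IBX. TMSOTf/Et3N (CH2Cl2, 0 °C) gives the more substituted C6=C7 trimethylsilyl enol ether, with the C3 hydroxyl silylated as well, the bis-silyl compound F6. Saegusa–Ito oxidation (Pd(OAc)2, MeCN, rt) gives the C3-O-trimethylsilyl enone F7. The K2CO3/MeOH conditions of step 13 then remove both the aryl acetate and the silyl ether to give 21.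

**Further compounds**
F1 | step 5 | (8aR)-7-hydroxy-8a-methyl-1,2,5,6,8,8a-hexahydroazulen-3(7H)-one ethylene ketal (C7 epimers) | OC1CCC=C2C3(OCCO3)CC[C@]2(C)C1
F2 | step 9 | (3aR,4S,8aR)-6,8a-dimethyl-4-(4,4,5,5-tetramethyl-1,3,2-dioxaborolan-2-yl)octahydroazulene-3,7-dione 7-ethylene ketal | CC1C[C@H](B2OC(C)(C)C(C)(C)O2)[C@@H]2[C@](C)(CCC2=O)CC13OCCO3
F3 | step 9 | (3aS,4S,8aR)-4-hydroxy-6,8a-dimethyloctahydroazulene-3,7-dione 7-ethylene ketal | CC1C[C@H](O)[C@@H]2[C@](C)(CCC2=O)CC13OCCO3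
F4 | step 9 | (3aS,4S,8aR)-6,8a-dimethyl-4-(triethylsilyloxy)octahydroazulene-3,7-dione 7-ethylene ketal | CC1C[C@H](O[Si](CC)(CC)CC)[C@@H]2[C@](C)(CCC2=O)CC13OCCO3
F5 | step 9 | (3R,3aS,4S,8aR)-3-hydroxy-6,8a-dimethyl-3-(propan-2-yl)-4-(triethylsilyloxy)octahydroazulen-7(1H)-one ethylene ketal | CC1C[C@H](O[Si](CC)(CC)CC)[C@@H]2[C@](C)(CC[C@@]2(O)C(C)C)CC13OCCO3
F6 | step 12 | (3R,3aS,4S,8aR)-6,8a-dimethyl-3-(propan-2-yl)-3,7-bis(trimethylsilyloxy)-1,2,3,3a,4,5,8,8a-octahydroazulen-4-yl 4-acetoxybenzoate | CC=1C[C@H](OC(=O)c2ccc(OC(C)=O)cc2)[C@@H]2[C@](C)(CC[C@@]2(O[Si](C)(C)C)C(C)C)CC=1O[Si](C)(C)C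
F7 | step 12 | (3R,3aS,4S,8aR)-6,8a-dimethyl-7-oxo-3-(propan-2-yl)-3-(trimethylsilyloxy)-1,2,3,3a,4,7,8,8a-octahydroazulen-4-yl 4-acetoxybenzoate | CC1=C[C@H](OC(=O)c2ccc(OC(C)=O)cc2)[C@@H]2[C@](C)(CC[C@@]2(O[Si](C)(C)C)C(C)C)CC1=O
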